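The numbers in the tables come from a simulation with made-up constants; the scatter is artificial.

Count the partner first.

in all of them: substrate 0.10 M
- red: partner 0.15 M; scavenger 0.10 M; the very flask that is asked about, followed so far
- ochre: partner 0.22 M; scavenger 0.10 M; run made earlier
- flask: partner 0.150 M; scavenger 0.100 M; time 6.0 d

red run (percent of the substrate charged)

| time / h | substrate / % | single product / % |
|---|---|---|
| 3.00 | 36.2 | 49.8 |
| 6.00 | 23.0 | 53.9 |
| 12.0 | 15.4 | 53.8 |
| 25.0 | 10.7 | 52.2 |
| 40.0 | 10.8 | 51.8 |

ochre run (percent of the substrate charged)

| time / d | substrate / % | single product / % |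
|---|---|---|
| 0.208 | 12.9 | 52.3 |
| 0.625 | 3.8 | 40.2 |
| 1.04 | 2.5 | 35.3 |
| 1.67 | 2.1 | 29.1 |
| 2.50 | 0.9 | 26.3 |

(readings scatter by 0.5 percentage points)

- the earlier runs were read with a standard deviation of 0.5 percentage points
- the earlier runs do not show how much of partner is bound; that part of a forecast is a guess

- part of the substrate that has reacted at 6.0 d
- share of the unused partner that is free and not bound as idle adduct, at 6.0 d

One partner stands in each single product, and the substrate missing from both columns is assumed here to carry two. With s and m as fractions of the substrate charge, and e as partner charged per substrate (1.50 in red), the partner yield φ is the share of the partner charge standing in products: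

φ = (2 − 2s − m)/e

In red it reads 84.3% at 25.0 h and 84.4% at 40.0 h. Holding φ and m to 6.0 d, my reckoning for the red flask is:

c = (φe + m)/2 = 89.2%

One number is not enough, though: φ as read in ochre goes from 75.8% at 1.67 d to 78.1% at 2.50 d, so red's value is carried for red's charge. Nor does φ show whether unused partner is free, so fr stays a guess.

The forecast, differing from this reckoning, gave 92% and 6%, holding that "the scavenger binds partner slowly". The flask gives 90.5% and 81.4%.

    partner + single product → bis adduct + released group (k = 4.33 × 10⁻⁴ M⁻¹ s⁻¹)
    partner + released group ⇌ idle adduct, settled at all times (K = 6.94 M⁻¹)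
    partner + bis adduct ⇌ triple product + released group (K = 3.00, k = 4.80 × 10⁻⁴ M⁻¹ s⁻¹)
    partner → decomposed reagent (k = 7.83 × 10⁻⁶ s⁻¹)
    substrate + partner → single product + released group (k = 0.00110 M⁻¹ s⁻¹)
    scavenger + released group → scavenged by-product (k = 8.96 × 10⁻⁴ M⁻¹ s⁻¹)

At 6.0 d the flask has φ = 88.7%, triple product counted with three partners, and holds 0.11% of its partner, the limiting reagent, free, beside 3.88 × 10⁻⁵ M of idle adduct. Red's φ and m, applied to the neighbour charged with 0.17 M of substrate and so 0.882 equiv of partner, give c = 63.1%. That neighbour reaches 67.9%, with φ = 94.6%.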